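From the constants I want one thing: the rate at which G ends up as E.Q in each flask.

- noon: G 0.057 M; E 0.0540 M; Z 0.0570 M; time 8.0 h
- dusk: G 0.057 M; E 0.110 M; Z 0.0570 M; time 8.0 h

    G → Q (k1 = 5.3 × 10⁻⁵ s⁻¹)
    J + Q ⇌ J.Q (K2 = 82 L mol⁻¹, k2 = 0.31 L mol⁻¹ s⁻¹)
    E + Q → E.Q (k3 = 6.8 L mol⁻¹ s⁻¹)
    G + Q → G.Q (k4 = 7.1 × 10⁻⁴ L mol⁻¹ s⁻¹)
    Z ⇌ J, rate k5*(cs5 - [J]) while solid is left; crystals form when [J] > cs5 (cs5 = 32 mM, k5 = 1.5 × 10⁻⁴ s⁻¹)

* which of these there is most of at the end, counted by the G in it, noon (E.Q / G.Q / J.Q / G)
* which of these there is most of at the end, counted by the G in it, dusk (E.Q / G.Q / J.Q / G)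
* final amount of the leader among these, as a percentage of the G charged, in noon
* final amount of the leader among these, as a percentage of the G charged, in dusk

- a species is counted by the G in it: one G.Q counts as two
- given per volume of solution although it is solid: Z
- at the start none of Z is in solution
- run time (noon): 8.0 h

G gives Q at 10.9 mM h⁻¹ at the start of both flasks. At the start of noon, E takes Q at 0.367 s⁻¹, much faster than J at its solubility does, 0.00992 s⁻¹, and much faster than G decays. So I treat G's decay as the rate-limiting step, and E.Q forms as fast as Q is made.

G's own fall slows that rate. I carry τ, the reciprocal of G's decay constant, 5.24 h, the time in which the rate of making Q falls by the factor e. Over 8.0 h the rate falls by a factor 4.60, so 78.3% of the G has become Q.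

Now I put that answer back in. E falls by a factor 5.75 in noon and 1.68 in dusk. Yet at the end of noon E still takes Q at 0.0638 s⁻¹, faster than J does and much faster than G decays. So I add no second slowing, and I commit to E.Q leading both flasks at 78.3%.

The forecast names E.Q for noon and E.Q for dusk, at 78.2% and 78.26%, holding that “E is the dominant trap for Q”. My own figure is the same for both flasks.

The flasks give E.Q at 78.2% in noon and E.Q at 78.3% in dusk. At 2.60 h in noon, Q has a half-life against E of 0.054 min, far shorter than the 3.6 h of G by its decay alone, and Q is made 1.00 times as fast as it is used. With τ, the first 4.00 h of noon carries 68.2% of the making, and the step's reading there is 68%.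

The answer would fail on the reading time. The noon flask read at 2.0 h has run 0.382 τ, which leaves 68.3% of the G and makes 31.7%, so G should lead. Computed, G leads there at 68.3%, with E.Q at 31.7%.

All constants were drawn at random within sensible limits; the flask was simulated.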